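**Plan**

- Retrosynthetic cuts, in order: the two O–Si bonds; the C4 carbonyl back to a cis-(3S,4S) benzylic alcohol; the C2/C3/C4 hydrogens back to an isoflavone; the aryl–carbonyl bond C4–C4a of ring C; the vinylic C2–O1 ether; last the chromene ring on ring B.
- Forward order: the ring B chromene is made first (propargyl ether Claisen cascade on 3,4-dihydroxybenzaldehyde). The aldehyde carbon is then homologated into the C2–C3–C4 unit, the ring A bromophenol is joined through O1, and ring C is closed last at C4–C4a to give the isoflavone.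
- Enabling feature: C4a of ring A lies between O1 and the 5-methoxy oxygen. A bromine there becomes a carbanion stabilised by both flanking oxygens, held in a six-membered array (C4a–C8a–O1–C2=C3–C4) with the cis ester carbon, so ring C closes at the most hindered ring A carbon with no regiochemical choice.
- Stereochemistry: C3 stays sp2 through all basic and organometallic steps. It is set at the end by catalyst-controlled asymmetric transfer hydrogenation of the isoflavone with dynamic kinetic resolution ((S,S) diamine ligand) to the (3S,4S) alcohol; re-oxidation of C4 leaves (3S).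

Key step: step 9

Remark: the stereocentre of the target is read as (3S); being alpha to the ketone and benzylic it is taken as base-labile, which the route uses for the dynamic kinetic resolution. TIPS = triisopropylsilyl, Ts = 4-methylbenzenesulfonyl.

**Route**

Step 1
Reactants: 1 3,4-dihydroxybenzaldehyde; 2 3-chloro-3-methylbut-1-yne
Product: 3 3-hydroxy-4-[(2-methylbut-3-yn-2-yl)oxy]benzaldehyde
Conditions: K2CO3 (1.05 equiv), KI, CuI (cat.), DMF, 50 °C
Reagents that add atoms: none
Why: Williamson-type etherification in which the 4-hydroxyl, para to the formyl group, is the more acidic phenol, so one equivalent of carbonate should give mainly the 4-phenoxide, which the tertiary propargylic chloride alkylates under copper/iodide assistance.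

Step 2
Reactants: 3 3-hydroxy-4-[(2-methylbut-3-yn-2-yl)oxy]benzaldehyde
Product: 5 8-hydroxy-2,2-dimethyl-2H-chromene-6-carbaldehyde, via allenyl catechol 4 (not isolated)
Conditions: N,N-diethylaniline, 170 °C
Reagents that add atoms: none
Why: Aromatic propargyl Claisen rearrangement to the only free ortho carbon gives allenyl catechol 4, which should pass by 1,5-hydrogen shift and oxa-6π electrocyclization to the 2,2-dimethyl-2H-chromene.

Step 3
Reactants: 5 8-hydroxy-2,2-dimethyl-2H-chromene-6-carbaldehyde
Product: 6 2,2-dimethyl-8-[(triisopropylsilyl)oxy]-2H-chromene-6-carbaldehyde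
Conditions: TIPSCl, imidazole, DMF, rt
Reagents that add atoms: triisopropylsilyl chloride, CC(C)[Si](Cl)(C(C)C)C(C)C
Why: Standard phenol silylation, the bulky triisopropylsilyl ether being chosen because it should survive tert-butyllithium, carbonate and formate/amine in the later steps.

Step 4
Reactants: 6 2,2-dimethyl-8-[(triisopropylsilyl)oxy]-2H-chromene-6-carbaldehyde; 7 ethyl diazoacetate
Product: 8 ethyl (Z)-2-{2,2-dimethyl-8-[(triisopropylsilyl)oxy]-2H-chromen-6-yl}-3-hydroxyprop-2-enoate
Conditions: HBF4·OEt2 (10 mol%), CH2Cl2, −78 °C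
Reagents that add atoms: none
Why: Acid-catalysed addition of the diazo ester to the aldehyde and loss of N2 with 1,2-shift of the electron-rich para-alkoxyaryl group (the aryl-migration mode of the Roskamp homologation) should give the alpha-formyl ester, which rests as its hydrogen-bonded (Z)-enol.

Step 5
Reactants: 8 ethyl (Z)-2-{2,2-dimethyl-8-[(triisopropylsilyl)oxy]-2H-chromen-6-yl}-3-hydroxyprop-2-enoate
Product: 9 ethyl (Z)-2-{2,2-dimethyl-8-[(triisopropylsilyl)oxy]-2H-chromen-6-yl}-3-(tosyloxy)prop-2-enoate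
Conditions: TsCl, N-methylimidazole, LiOH, MeCN, 0 °C
Reagents that add atoms: p-toluenesulfonyl chloride, Cc1ccc(cc1)S(Cl)(=O)=O
Why: O-Sulfonylation of the lithium-chelated enolate, in which lithium holds the enolate oxygen cis to the ester carbonyl, should fix the (Z) enol tosylate.

Step 6
Reactants: 10 5-methoxybenzene-1,3-diol (5-methoxyresorcinol)
Product: 11 4-bromo-5-methoxybenzene-1,3-diol
Conditions: NBS (1.0 equiv), CH2Cl2, −78 °C → 0 °C
Reagents that add atoms: N-bromosuccinimide, O=C1CCC(=O)N1Br
Why: Electrophilic aromatic bromination should go to the carbon para to one hydroxyl and ortho to the other (C4, equivalent to C6), which is more activated and statistically favoured over C2 between the hydroxyls.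

Step 7
Reactants: 11 4-bromo-5-methoxybenzene-1,3-diol
Product: 12 2-bromo-3-methoxy-5-[(triisopropylsilyl)oxy]phenol
Conditions: TIPSCl (1.0 equiv), imidazole, CH2Cl2, 0 °C
Reagents that add atoms: triisopropylsilyl chloride, CC(C)[Si](Cl)(C(C)C)C(C)C
Why: The bulky silyl chloride should silylate the unhindered hydroxyl para to bromine in preference to the hydroxyl flanked by, and hydrogen-bonded to, the ortho bromine.

Step 8
Reactants: 9 ethyl (Z)-2-{2,2-dimethyl-8-[(triisopropylsilyl)oxy]-2H-chromen-6-yl}-3-(tosyloxy)prop-2-enoate; 12 2-bromo-3-methoxy-5-[(triisopropylsilyl)oxy]phenol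
Product: 13 ethyl (Z)-3-{2-bromo-3-methoxy-5-[(triisopropylsilyl)oxy]phenoxy}-2-{2,2-dimethyl-8-[(triisopropylsilyl)oxy]-2H-chromen-6-yl}prop-2-enoate
Conditions: Cs2CO3 (1.05 equiv), MeCN, 0 °C → rt
Reagents that add atoms: none
Why: Nucleophilic vinylic substitution by addition–elimination on the beta-tosyloxy acrylate, which for a good leaving group on an ester-activated alkene should proceed with retention, so that the aryloxy group stays cis to the ester.

Step 9
Reactants: 13 ethyl (Z)-3-{2-bromo-3-methoxy-5-[(triisopropylsilyl)oxy]phenoxy}-2-{2,2-dimethyl-8-[(triisopropylsilyl)oxy]-2H-chromen-6-yl}prop-2-enoate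
Product: 15 3-{2,2-dimethyl-8-[(triisopropylsilyl)oxy]-2H-chromen-6-yl}-5-methoxy-7-[(triisopropylsilyl)oxy]-4H-chromen-4-one, via aryllithium 14 (not isolated)
Conditions: t-BuLi (2.0 equiv), THF, −95 °C → −20 °C; then H2O
Reagents that add atoms: none
Why: Bromine–lithium exchange at C4a, faster at −95 °C than any addition of tert-butyllithium, gives aryllithium 14, whose carbanion attacks the ester carbonyl held cis to the aryloxy group, and the tetrahedral lithium alkoxide expels ethoxide to give the chromen-4-one. The closest known reaction type is the Parham cyclization, the cycloacylation of an aryllithium made by halogen–lithium exchange onto a tethered ester. Ring C is closed in the 6-exo-trig mode at the C4–C4a bond. No stereocentre is formed: the product is the achiral isoflavone, which has no acidic alpha-hydrogen and so cannot be enolised or ring-opened by the ethoxide set free. The step needs regioselectivity on ring A (C4a between O1 and the methoxy group, not the carbon between O1 and the silyloxy group), which the position of the bromine secures, and it needs the (Z) alkene geometry from steps 5 and 8 so that C4a can reach C4. Exchange should win over conjugate addition because the acrylate is donor-substituted (a vinylogous carbonate) and because exactly two equivalents of tert-butyllithium are used, the second being consumed by the tert-butyl bromide.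

Step 10
Reactants: 15 3-{2,2-dimethyl-8-[(triisopropylsilyl)oxy]-2H-chromen-6-yl}-5-methoxy-7-[(triisopropylsilyl)oxy]-4H-chromen-4-one
Product: 17 (3S,4S)-3-{2,2-dimethyl-8-[(triisopropylsilyl)oxy]-2H-chromen-6-yl}-5-methoxy-7-[(triisopropylsilyl)oxy]chroman-4-ol, via racemic isoflavanone 16 (not isolated)
Conditions: RuCl[(S,S)-TsDPEN](mesitylene) (cat.), HCO2H/Et3N (1:1), EtOAc, 40 °C
Reagents that add atoms: none
Why: Noyori–Ikariya asymmetric transfer hydrogenation in cascade, in which conjugate reduction gives racemic isoflavanone 16, C3 of 16 epimerises through the enol under the amine, and the (S,S) catalyst should reduce the (3S) ketone selectively to the cis alcohol, setting C4 (S) by catalyst control and C3 (S) by dynamic kinetic resolution.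

Step 11
Reactants: 17 (3S,4S)-3-{2,2-dimethyl-8-[(triisopropylsilyl)oxy]-2H-chromen-6-yl}-5-methoxy-7-[(triisopropylsilyl)oxy]chroman-4-ol
Product: 18 (3S)-3-{2,2-dimethyl-8-[(triisopropylsilyl)oxy]-2H-chromen-6-yl}-5-methoxy-7-[(triisopropylsilyl)oxy]chroman-4-one
Conditions: Dess–Martin periodinane, pyridine, CH2Cl2, 0 °C
Reagents that add atoms: none
Why: Dess–Martin oxidation under buffered, non-enolising conditions removes the C4 stereocentre and should leave the enolisable C3 centre and the acid-sensitive benzylic position untouched.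

Step 12
Reactants: 18 (3S)-3-{2,2-dimethyl-8-[(triisopropylsilyl)oxy]-2H-chromen-6-yl}-5-methoxy-7-[(triisopropylsilyl)oxy]chroman-4-one
Product: 19 (3S)-7-hydroxy-3-(8-hydroxy-2,2-dimethyl-2H-chromen-6-yl)-5-methoxychroman-4-one
Conditions: Bu4NF, AcOH (1:1), THF, 0 °C
Reagents that add atoms: none
Why: Fluoride cleaves both aryl silyl ethers, and the acetic acid buffer should keep the medium from becoming basic enough to epimerise C3 through the enolate.

**Compound list**

1 | 3,4-dihydroxybenzaldehyde | O=Cc1ccc(O)c(O)c1 | starting material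
2 | 3-chloro-3-methylbut-1-yne | CC(C)(Cl)C#C | starting material
3 | 3-hydroxy-4-[(2-methylbut-3-yn-2-yl)oxy]benzaldehyde | O=Cc1ccc(OC(C)(C)C#C)c(O)c1 | intermediate
4 | 3,4-dihydroxy-5-(3-methylbuta-1,2-dien-1-yl)benzaldehyde (allenyl catechol; not isolated) | O=Cc1cc(O)c(O)c(C=C=C(C)C)c1 | intermediate
5 | 8-hydroxy-2,2-dimethyl-2H-chromene-6-carbaldehyde | O=Cc1cc(O)c2OC(C)(C)C=Cc2c1 | intermediate
6 | 2,2-dimethyl-8-[(triisopropylsilyl)oxy]-2H-chromene-6-carbaldehyde | O=Cc1cc(O[Si](C(C)C)(C(C)C)C(C)C)c2OC(C)(C)C=Cc2c1 | intermediate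
7 | ethyl diazoacetate | CCOC(=O)C=[N+]=[N-] | starting material
8 | ethyl (Z)-2-{2,2-dimethyl-8-[(triisopropylsilyl)oxy]-2H-chromen-6-yl}-3-hydroxyprop-2-enoate | CCOC(=O)/C(=C\O)c1cc(O[Si](C(C)C)(C(C)C)C(C)C)c2OC(C)(C)C=Cc2c1 | intermediate
9 | ethyl (Z)-2-{2,2-dimethyl-8-[(triisopropylsilyl)oxy]-2H-chromen-6-yl}-3-(tosyloxy)prop-2-enoate | CCOC(=O)/C(=C\OS(=O)(=O)c1ccc(C)cc1)c1cc(O[Si](C(C)C)(C(C)C)C(C)C)c2OC(C)(C)C=Cc2c1 | intermediate
10 | 5-methoxybenzene-1,3-diol | COc1cc(O)cc(O)c1 | starting material
11 | 4-bromo-5-methoxybenzene-1,3-diol | COc1cc(O)cc(O)c1Br | intermediate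
12 | 2-bromo-3-methoxy-5-[(triisopropylsilyl)oxy]phenol | COc1cc(O[Si](C(C)C)(C(C)C)C(C)C)cc(O)c1Br | intermediate
13 | ethyl (Z)-3-{2-bromo-3-methoxy-5-[(triisopropylsilyl)oxy]phenoxy}-2-{2,2-dimethyl-8-[(triisopropylsilyl)oxy]-2H-chromen-6-yl}prop-2-enoate | CCOC(=O)/C(=C\Oc1cc(O[Si](C(C)C)(C(C)C)C(C)C)cc(OC)c1Br)c1cc(O[Si](C(C)C)(C(C)C)C(C)C)c2OC(C)(C)C=Cc2c1 | intermediate
14 | ethyl (Z)-2-{2,2-dimethyl-8-[(triisopropylsilyl)oxy]-2H-chromen-6-yl}-3-{2-lithio-3-methoxy-5-[(triisopropylsilyl)oxy]phenoxy}prop-2-enoate (aryllithium; not isolated) | CCOC(=O)/C(=C\Oc1cc(O[Si](C(C)C)(C(C)C)C(C)C)cc(OC)c1[Li])c1cc(O[Si](C(C)C)(C(C)C)C(C)C)c2OC(C)(C)C=Cc2c1 | intermediate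
15 | 3-{2,2-dimethyl-8-[(triisopropylsilyl)oxy]-2H-chromen-6-yl}-5-methoxy-7-[(triisopropylsilyl)oxy]-4H-chromen-4-one | COc1cc(O[Si](C(C)C)(C(C)C)C(C)C)cc2occ(-c3cc(O[Si](C(C)C)(C(C)C)C(C)C)c4OC(C)(C)C=Cc4c3)c(=O)c12 | intermediate
16 | racemic 3-{2,2-dimethyl-8-[(triisopropylsilyl)oxy]-2H-chromen-6-yl}-5-methoxy-7-[(triisopropylsilyl)oxy]chroman-4-one (not isolated) | COc1cc(O[Si](C(C)C)(C(C)C)C(C)C)cc2c1C(=O)C(c1cc(O[Si](C(C)C)(C(C)C)C(C)C)c3OC(C)(C)C=Cc3c1)CO2 | intermediate
17 | (3S,4S)-3-{2,2-dimethyl-8-[(triisopropylsilyl)oxy]-2H-chromen-6-yl}-5-methoxy-7-[(triisopropylsilyl)oxy]chroman-4-ol (cis) | COc1cc(O[Si](C(C)C)(C(C)C)C(C)C)cc2c1[C@@H](O)[C@@H](c1cc(O[Si](C(C)C)(C(C)C)C(C)C)c3OC(C)(C)C=Cc3c1)CO2 | intermediate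
18 | (3S)-3-{2,2-dimethyl-8-[(triisopropylsilyl)oxy]-2H-chromen-6-yl}-5-methoxy-7-[(triisopropylsilyl)oxy]chroman-4-one | COc1cc(O[Si](C(C)C)(C(C)C)C(C)C)cc2c1C(=O)[C@@H](c1cc(O[Si](C(C)C)(C(C)C)C(C)C)c3OC(C)(C)C=Cc3c1)CO2 | intermediate
19 | (3S)-7-hydroxy-3-(8-hydroxy-2,2-dimethyl-2H-chromen-6-yl)-5-methoxychroman-4-one | COc1cc(O)cc2c1C(=O)[C@@H](c1cc(O)c3c(c1)C=CC(C)(C)O3)CO2 | target

**Count**

Total steps: 12. Longest linear sequence: 10 steps (1 → 3 → 5 → 6 → 8 → 9 → 13 → 15 → 17 → 18 → 19); ring A (10 → 11 → 12) is a two-step branch.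

**Steps most likely to fail, with fallbacks**

Step 9. The aryllithium may be protonated before it cyclises, or the alkyllithium may add to the acrylate before exchange. The carbanion also cannot reach the ester if the alkene geometry has drifted toward (E) during step 8. The fallback moves the ring closure from carbanion chemistry to palladium catalysis at the aldehyde oxidation level. Setting out from 13, i-Bu2AlH (toluene, −78 °C) should reduce the ester to (Z)-3-{2-bromo-3-methoxy-5-[(triisopropylsilyl)oxy]phenoxy}-2-{2,2-dimethyl-8-[(triisopropylsilyl)oxy]-2H-chromen-6-yl}prop-2-en-1-ol F1. MnO2 (CH2Cl2, rt) should then give the corresponding (Z)-prop-2-enal F2. Pd(OAc)2/rac-BINAP with Cs2CO3 in dioxane at 110 °C (intramolecular acylation of an aryl bromide by an aldehyde C–H bond) should close the same C4–C4a bond and return to the route at 15. At that temperature the push–pull enal can equilibrate its geometry, so both alkene isomers should converge.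

Step 10. Hydride transfer to a ketone deactivated by three oxygen donors may be slow. The very electron-rich benzylic alcohol may ionise and be reduced further with loss of the C4 oxygen. Incomplete equilibration of C3 would erode the selectivity. The fallback sets C3 by enantioselective protonation, with no C4 alcohol on the way. Setting out from 15, conjugate reduction with LiBH(s-Bu)3 (THF, −78 °C) and trapping of the enolate with Me3SiCl should give the silyl enol ether {[3-{2,2-dimethyl-8-[(triisopropylsilyl)oxy]-2H-chromen-6-yl}-5-methoxy-7-[(triisopropylsilyl)oxy]-2H-chromen-4-yl]oxy}trimethylsilane F3. Catalytic enantioselective protonation of F3 with a BINOL-derived chiral N-triflyl thiophosphoramide and phenol as the stoichiometric proton source (toluene, rt), the catalyst enantiomer being chosen for (3S), should return to the route at 18.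

Step 6. Bromination may go to C2 between the two hydroxyls or proceed to polybromination of the very electron-rich ring, and the silylation of step 7 may then pick the wrong hydroxyl. The fallback replaces electrophilic substitution by directed ortho-metalation. Setting out from 10, statistical monosilylation (TIPSCl, imidazole) should give 3-methoxy-5-[(triisopropylsilyl)oxy]phenol F4. Chloromethyl methyl ether with i-Pr2NEt should give triisopropyl[3-methoxy-5-(methoxymethoxy)phenoxy]silane F5. n-BuLi (THF, 0 °C) should lithiate the only carbon flanked by two coordinating oxygens (between the methoxymethoxy and methoxy groups), and quenching with 1,2-dibromotetrachloroethane should give [4-bromo-3-methoxy-5-(methoxymethoxy)phenoxy]triisopropylsilane F6. Mild acid methanolysis of the acetal (HCl cat., MeOH) should return to the route at 12.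

**Further compounds**

F1 | step 9 | (Z)-3-{2-bromo-3-methoxy-5-[(triisopropylsilyl)oxy]phenoxy}-2-{2,2-dimethyl-8-[(triisopropylsilyl)oxy]-2H-chromen-6-yl}prop-2-en-1-ol | OC/C(=C\Oc1cc(O[Si](C(C)C)(C(C)C)C(C)C)cc(OC)c1Br)c1cc(O[Si](C(C)C)(C(C)C)C(C)C)c2OC(C)(C)C=Cc2c1
F2 | step 9 | (Z)-3-{2-bromo-3-methoxy-5-[(triisopropylsilyl)oxy]phenoxy}-2-{2,2-dimethyl-8-[(triisopropylsilyl)oxy]-2H-chromen-6-yl}prop-2-enal | O=C/C(=C\Oc1cc(O[Si](C(C)C)(C(C)C)C(C)C)cc(OC)c1Br)c1cc(O[Si](C(C)C)(C(C)C)C(C)C)c2OC(C)(C)C=Cc2c1
F3 | step 10 | {[3-{2,2-dimethyl-8-[(triisopropylsilyl)oxy]-2H-chromen-6-yl}-5-methoxy-7-[(triisopropylsilyl)oxy]-2H-chromen-4-yl]oxy}trimethylsilane | COc1cc(O[Si](C(C)C)(C(C)C)C(C)C)cc2c1C(O[Si](C)(C)C)=C(c1cc(O[Si](C(C)C)(C(C)C)C(C)C)c3OC(C)(C)C=Cc3c1)CO2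
F4 | step 6 | 3-methoxy-5-[(triisopropylsilyl)oxy]phenol | COc1cc(O)cc(O[Si](C(C)C)(C(C)C)C(C)C)c1
F5 | step 6 | triisopropyl[3-methoxy-5-(methoxymethoxy)phenoxy]silane | COCOc1cc(OC)cc(O[Si](C(C)C)(C(C)C)C(C)C)c1
F6 | step 6 | [4-bromo-3-methoxy-5-(methoxymethoxy)phenoxy]triisopropylsilane | COCOc1cc(O[Si](C(C)C)(C(C)C)C(C)C)cc(OC)c1Br
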